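**Retrosynthetic overview**

- The strategy rests on the C7 spiro-oxirane (C7–O–C14) carried on ring carbon C6 and bonded directly to the C8 ketone. C7 and C8 are neighbouring carbons at carbonyl oxidation level, so the C7–C8 bond is cut with C8 as an acyl anion (a lithiated prenyl dithiane) and C7/C14 as a chloroacetyl group on C6.
- Target 26 ⇐ prenyl ketone 25 (Schenck ene) ⇐ dithiane 24 ⇐ spiro-oxirane dithiane 19 (C2 deprotection and oxidation, C1 deprotection and acylation).
- 19 ⇐ chloromethyl ketone 12 + 2-prenyl-1,3-dithiane 16, with oxirane closure in the same flask.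
- 12 ⇐ (R)-carvone 1: α′-hydroxylation (C1), Luche reduction (C2), hydroxyl-directed epoxidation (C3/C4), isopropenyl → acetyl → chloroacetyl.
- Ring order: the cyclohexane comes from carvone; the C3/C4 oxirane is closed in step 4; the C7/C14 spiro-oxirane is closed in step 9.

Key step: step 9

Remark on the chemistry: ring carbons are labelled C1 (O-bearing CH, the α′ carbon of carvone), C2 (carbonyl carbon of carvone), C3 (methyl-bearing), C4, C5 (CH2) and C6 (the carvone stereocentre); C7 is the isopropenyl-derived quaternary carbon, C14 its CH2, and C8–C11 the chain. The C6 centre of the target has the same spatial arrangement as the stereocentre of (R)-carvone, and the target is (1S,3S,4S,6R,7R) in these labels.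

**Route**

Step 1
Reactants: 1 (R)-carvone
Product: 3 trans-C1-hydroxycarvone (OH on C1 anti to the C6 isopropenyl group), via sodium dienolate of carvone 2 (not isolated)
Conditions: NaN(SiMe3)2, THF, −78 °C; then trans-2-(phenylsulfonyl)-3-phenyloxaziridine, −78 °C; NH4Cl (aq)
Reagents that add atoms: trans-2-(phenylsulfonyl)-3-phenyloxaziridine, O=S(=O)(N1OC1c1ccccc1)c1ccccc1
Why: Kinetic deprotonation at the α′ methylene gives the cross-conjugated dienolate, and Davis enolate hydroxylation should deliver oxygen to C1 on the face away from the neighbouring C6 isopropenyl group, which sets the trans C1/C6 relationship; any cis isomer would be removed by chromatography here or after silylation.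

Step 2
Reactants: 3 trans-C1-hydroxycarvone
Product: 4 C1 tert-butyldimethylsilyl ether of 3
Conditions: TBSCl, imidazole, DMF, 0 → 20 °C
Reagents that add atoms: tert-butyldimethylsilyl chloride, CC(C)(C)[Si](C)(C)Cl
Why: Imidazole-promoted silyl ether formation protects the α-ketol with a bulky, non-coordinating group that should survive the organolithium steps and that the stereocontrol of step 9 depends on.

Step 3
Reactants: 4 C1 TBS ether
Product: 5 allylic alcohol with the C2 hydroxyl cis to the C6 isopropenyl group and trans to C1–OTBS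
Conditions: NaBH4, CeCl3·7H2O, MeOH, −78 → −40 °C
Reagents that add atoms: none
Why: Luche 1,2-reduction of the enone by axial hydride delivery to the half-chair, in which C1–OTBS and the C6 isopropenyl group are both equatorial, should give the equatorial C2 alcohol, the same sense as the reduction of carvone to cis-carveol.

Step 4
Reactants: 5 allylic alcohol
Product: 6 epoxy alcohol with the C3/C4 oxirane on the face of the C2 hydroxyl (cis to the C6 isopropenyl group)
Conditions: VO(acac)2 (cat.), t-BuOOH, CH2Cl2, 0 → 20 °C
Reagents that add atoms: tert-butyl hydroperoxide, CC(C)(C)OO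
Why: In the vanadium-catalysed hydroxyl-directed epoxidation the vanadate ester of the C2 alcohol delivers the peroxide oxygen to the syn face of C3=C4, which sets C3 and C4 and leaves the non-allylic isopropenyl alkene untouched.

Step 5
Reactants: 6 epoxy alcohol
Product: 7 C2 triethylsilyl ether of 6
Conditions: Et3SiCl, imidazole, 4-(dimethylamino)pyridine (cat.), DMF, 0 → 20 °C
Reagents that add atoms: chlorotriethylsilane, CC[Si](Cl)(CC)CC
Why: Silyl ether formation under mild base caps the C2 hydroxyl with a group more labile than TBS, so that C2 can later be unmasked alone.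

Step 6
Reactants: 7 bis-silyl ether with C6 isopropenyl
Product: 9 methyl ketone (acetyl group on C6), via secondary ozonide 8 (not isolated)
Conditions: O3, CH2Cl2, −78 °C; then PPh3, −78 → 20 °C
Reagents that add atoms: ozone, [O-][O+]=O
Why: Ozonolysis by 1,3-dipolar cycloaddition and Criegee recombination, followed by phosphine reduction of the ozonide, cleaves the only alkene under neutral conditions that cannot epimerise C6.

Step 7
Reactants: 9 methyl ketone
Product: 12 chloromethyl ketone (chloroacetyl group on C6), via lithium enolate 10 (not isolated), via trimethylsilyl enol ether 11 (not isolated)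
Conditions: LiN(i-Pr)2, THF, −78 °C; Me3SiCl, −78 → 0 °C; then N-chlorosuccinimide, 0 °C
Reagents that add atoms: N-chlorosuccinimide, O=C1CCC(=O)N1Cl
Why: Kinetic deprotonation by the hindered amide takes the methyl hydrogen in preference to the C6 methine, and electrophilic chlorination of the resulting terminal enol silane places chlorine on C14 only.

Step 8
Reactants: 13 1,3-dithiane; 14 prenyl bromide
Product: 16 2-(3-methylbut-2-en-1-yl)-1,3-dithiane, via 2-lithio-1,3-dithiane 15 (not isolated)
Conditions: n-BuLi, THF, −30 °C; then 14, −78 → 0 °C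
Reagents that add atoms: none
Why: Corey–Seebach alkylation, in which the soft dithianyl anion displaces the primary allylic bromide in an SN2 reaction at the unsubstituted terminus.

Step 9
Reactants: 12 chloromethyl ketone; 16 2-(3-methylbut-2-en-1-yl)-1,3-dithiane
Product: 19 spiro-oxirane with C8 masked as the prenyl dithiane (C1 OTBS and C2 OTES), via 2-lithio-2-(3-methylbut-2-en-1-yl)-1,3-dithiane 17 (not isolated), via lithium alkoxide of the C7 chlorohydrin 18 (not isolated)
Conditions: 16, n-BuLi, THF, −20 °C; then 12 in THF added at −78 °C; then warm to 20 °C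
Reagents that add atoms: none
Why: The tertiary dithianyl lithium 17, C8 with reversed polarity, adds 1,2 to the C7 carbonyl of 12 to give alkoxide 18, which on warming displaces the primary chloride at C14 and so forms the C7–C8 bond and the C7–O–C14 oxirane in one flask. The closest known reaction types are the Corey–Seebach addition of 2-lithio-1,3-dithianes to ketones and the addition of organolithium reagents to chloromethyl ketones with closure to 2,2-disubstituted oxiranes. The oxirane closes by a 3-exo-tet intramolecular Williamson substitution, with the C7 oxygen as nucleophile and no bond to C7 broken. The new stereocentre C7 is controlled by C6 through a Felkin–Anh transition state: the C6–C1 bond carrying the bulky OTBS lies anti to the incoming carbanion, which passes the C6 hydrogen and not the C5 methylene, and this places O, C8 and C14 counterclockwise when viewed from C6, the (7R) arrangement of the target. TBS is kept at C1 because a coordinating ether there would be expected to bridge lithium between the C1 and C7 oxygens and direct attack to the opposite face. The step needs carbonyl addition to outrun enolisation of the chloroacetyl group and SN2 displacement at C14, which the inductively activated carbonyl, the low temperature, THF without polar additives and addition of the ketone to an excess of the anion should secure, while the silyl ethers and the trisubstituted oxirane are inert at −78 °C.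

Step 10
Reactants: 19 spiro-oxirane dithiane
Product: 20 C2 alcohol (C1 OTBS retained)
Conditions: HF·pyridine, pyridine, THF, 0 °C
Reagents that add atoms: none
Why: Buffered fluoride desilylation should cleave the triethylsilyl ether well before the TBS ether, and the cis relationship of the C2 hydroxyl and the C3/C4 oxirane rules out Payne rearrangement.

Step 11
Reactants: 20 C2 alcohol
Product: 21 C2 ketone (α,β-epoxy ketone with C1 OTBS)
Conditions: SO3·pyridine, DMSO, i-Pr2NEt, CH2Cl2, 0 °C
Reagents that add atoms: none
Why: Parikh–Doering oxidation with activated DMSO oxidises the hindered secondary alcohol without touching the dithiane sulfur atoms, which hypervalent iodine oxidants could attack.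

Step 12
Reactants: 21 C2 ketone
Product: 22 α-ketol (free C1 hydroxyl)
Conditions: Bu4NF, AcOH, THF, 0 → 20 °C
Reagents that add atoms: none
Why: Fluoride desilylation of the activated α-silyloxy ketone, buffered with acetic acid so that the liberated α-ketol is not exposed to base that could epimerise C1 or shift the acyloin.

Step 13
Reactants: 22 α-ketol; 23 isovaleric anhydride
Product: 24 C1 isovalerate (C8 still the prenyl dithiane)
Conditions: 4-(dimethylamino)pyridine (cat.), pyridine, CH2Cl2, 0 °C
Reagents that add atoms: none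
Why: Nucleophilic-catalysed acyl transfer from the anhydride esterifies the only free hydroxyl with retention at C1, the equatorial trans arrangement being the stable one in any case.

Step 14
Reactants: 24 isovalerate dithiane
Product: 25 β,γ-unsaturated C8 ketone (prenyl ketone)
Conditions: MeI, CaCO3, MeCN/H2O, 40 °C
Reagents that add atoms: water, O
Why: Alkylative dithiane hydrolysis (S-methylation, ring opening to the thionium ion and capture by water) runs near neutrality, which should spare both oxiranes and the ester and keep the C10=C11 alkene out of conjugation.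

Step 15
Reactants: 25 prenyl ketone
Product: 26 target hydroperoxide
Conditions: O2, visible light, 5,10,15,20-tetraphenylporphyrin (cat.), CH2Cl2, −20 °C
Reagents that add atoms: dioxygen (as singlet oxygen), O=O
Why: In the Schenck ene reaction singlet oxygen adds to C10=C11 and abstracts a C9 hydrogen, which the adjacent C8 carbonyl activates, so that the alkene shifts into conjugation as the (E)-C9=C10 enone and the hydroperoxide is placed on the tertiary C11.

**Compound list**

1 | (R)-carvone | CC1=CC[C@H](CC1=O)C(C)=C | starting material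
2 | sodium cross-conjugated dienolate of carvone (not isolated) | CC1=CC[C@H](C=C1O[Na])C(C)=C | intermediate
3 | trans-C1-hydroxycarvone (OH anti to C6 isopropenyl) | O[C@@H]1C(=O)C(C)=CC[C@H]1C(C)=C | intermediate
4 | C1 TBS ether of 3 | CC(C)(C)[Si](C)(C)O[C@@H]1C(=O)C(C)=CC[C@H]1C(C)=C | intermediate
5 | C2 allylic alcohol (OH cis to C6 isopropenyl, trans to C1 OTBS) | CC(C)(C)[Si](C)(C)O[C@@H]1[C@@H](O)C(C)=CC[C@H]1C(C)=C | intermediate
6 | C3/C4 epoxy alcohol (oxirane syn to C2 OH) | CC(C)(C)[Si](C)(C)O[C@@H]1[C@@H](O)[C@@]2(C)O[C@H]2C[C@H]1C(C)=C | intermediate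
7 | C2 TES ether of 6 | CC(C)(C)[Si](C)(C)O[C@@H]1[C@@H](O[Si](CC)(CC)CC)[C@@]2(C)O[C@H]2C[C@H]1C(C)=C | intermediate
8 | secondary ozonide of 7 (3-methyl-1,2,4-trioxolan-3-yl on C6, mixture at the trioxolane carbon; not isolated) | CC(C)(C)[Si](C)(C)O[C@@H]1[C@@H](O[Si](CC)(CC)CC)[C@@]2(C)O[C@H]2C[C@H]1C3(C)OCOO3 | intermediate
9 | methyl ketone (acetyl on C6) | CC(C)(C)[Si](C)(C)O[C@@H]1[C@@H](O[Si](CC)(CC)CC)[C@@]2(C)O[C@H]2C[C@H]1C(C)=O | intermediate
10 | terminal lithium enolate of 9 (not isolated) | CC(C)(C)[Si](C)(C)O[C@@H]1[C@@H](O[Si](CC)(CC)CC)[C@@]2(C)O[C@H]2C[C@H]1C(=C)O[Li] | intermediate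
11 | trimethylsilyl enol ether of 9 (not isolated) | CC(C)(C)[Si](C)(C)O[C@@H]1[C@@H](O[Si](CC)(CC)CC)[C@@]2(C)O[C@H]2C[C@H]1C(=C)O[Si](C)(C)C | intermediate
12 | chloromethyl ketone (chloroacetyl on C6) | CC(C)(C)[Si](C)(C)O[C@@H]1[C@@H](O[Si](CC)(CC)CC)[C@@]2(C)O[C@H]2C[C@H]1C(=O)CCl | intermediate
13 | 1,3-dithiane | C1CSCSC1 | starting material
14 | prenyl bromide (1-bromo-3-methylbut-2-ene) | CC(C)=CCBr | starting material
15 | 2-lithio-1,3-dithiane (not isolated) | [Li]C1SCCCS1 | intermediate
16 | 2-(3-methylbut-2-en-1-yl)-1,3-dithiane | CC(C)=CCC1SCCCS1 | intermediate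
17 | 2-lithio-2-(3-methylbut-2-en-1-yl)-1,3-dithiane (not isolated) | [Li]C1(CC=C(C)C)SCCCS1 | intermediate
18 | lithium alkoxide of the C7 chlorohydrin (not isolated) | CC(C)(C)[Si](C)(C)O[C@@H]1[C@@H](O[Si](CC)(CC)CC)[C@@]2(C)O[C@H]2C[C@H]1[C@@](O[Li])(CCl)C3(CC=C(C)C)SCCCS3 | intermediate
19 | spiro-oxirane, C8 as prenyl dithiane, C1 OTBS, C2 OTES | CC(C)(C)[Si](C)(C)O[C@@H]1[C@@H](O[Si](CC)(CC)CC)[C@@]2(C)O[C@H]2C[C@H]1[C@]3(C4(CC=C(C)C)SCCCS4)CO3 | intermediate
20 | C2 alcohol, C1 OTBS, dithiane | CC(C)(C)[Si](C)(C)O[C@@H]1[C@@H](O)[C@@]2(C)O[C@H]2C[C@H]1[C@]3(C4(CC=C(C)C)SCCCS4)CO3 | intermediate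
21 | C2 ketone, C1 OTBS, dithiane | CC(C)(C)[Si](C)(C)O[C@@H]1C(=O)[C@@]2(C)O[C@H]2C[C@H]1[C@]3(C4(CC=C(C)C)SCCCS4)CO3 | intermediate
22 | α-ketol (C1 OH, C2 ketone), dithiane | O[C@@H]1C(=O)[C@@]2(C)O[C@H]2C[C@H]1[C@]3(C4(CC=C(C)C)SCCCS4)CO3 | intermediate
23 | isovaleric anhydride | CC(C)CC(=O)OC(=O)CC(C)C | starting material
24 | C1 isovalerate, dithiane | CC(C)CC(=O)O[C@@H]1C(=O)[C@@]2(C)O[C@H]2C[C@H]1[C@]3(C4(CC=C(C)C)SCCCS4)CO3 | intermediate
25 | C1 isovalerate, β,γ-unsaturated C8 ketone | CC(C)CC(=O)O[C@@H]1C(=O)[C@@]2(C)O[C@H]2C[C@H]1[C@]3(C(=O)CC=C(C)C)CO3 | intermediate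
26 | CNP0131119.1, (1S,3S,4S,6R,7R) in the labels used here, (E)-enone with C11 hydroperoxide | CC(C)CC(=O)O[C@@H]1C(=O)[C@@]2(C)O[C@H]2C[C@H]1[C@]1(C(=O)/C=C/C(C)(C)OO)CO1 | target

**Step count**

Total steps: 15. Longest linear sequence: 14 steps (steps 1–7 and 9–15 from (R)-carvone); step 8 is a one-step side branch.

**Steps most likely to fail**

1. Step 9. Proton transfer from the acidic chloroacetyl group to the hindered tertiary carbanion, or direct displacement of chloride at C14, may outrun carbonyl addition; facial selectivity at C7 may also be incomplete. The fallback sets out from methyl ketone 9 and comes back at alcohol 20. Enol silane 11, made as in step 7, would be oxidised under Rubottom conditions (m-CPBA, NaHCO3, CH2Cl2, then mild acid) to the hydroxymethyl ketone F1. Silylation (Et3SiCl, imidazole) would give the triethylsilyloxymethyl ketone F2, which carries no leaving group and is less acidic. Addition of 17 at −78 °C should then give the tertiary carbinol F3 under the same Felkin–Anh bias. HF·pyridine would remove both triethylsilyl groups to give the triol F4. Tosylation at the primary hydroxyl (TsCl, pyridine, 0 °C) would give the monotosylate F5, and K2CO3 in MeOH would close the oxirane from the C7 alkoxide to 20. The C–C bond formation and the ring closure are thereby separated.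

2. Step 15. Hydrogen abstraction from a C11 methyl group may compete with abstraction at C9, giving the secondary allylic hydroperoxide with an isopropenyl terminus, and the hydroperoxide may not survive purification. The fallback sets out from 25 and comes back at 26, and installs the peroxide by cobalt-catalysed Markovnikov hydroperoxysilylation. The photooxygenation is run without regard to its regiochemistry, and the methyl-abstraction product, the C10 hydroperoxide F6 (C10 epimers), is reduced with PPh3 to the β-hydroxy ketone F7. Isayama–Mukaiyama peroxidation of its 1,1-disubstituted alkene (Co(acac)2, Et3SiH, O2, ClCH2CH2Cl, 20 °C) should give the tertiary triethylsilyl peroxide F8. Mesylation with E1cB elimination (MsCl, Et3N, 0 °C) would give the (E)-enone silyl peroxide F9, and HF·pyridine would free the hydroperoxide 26.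

3. Step 14. Hydrolysis of the hindered dithiane next to the quaternary C7 may be slow, and prolonged warming may let the β,γ-alkene move into conjugation or degrade the epoxy ketone and the ester. The fallback sets out from 19 and comes back at 25, and unmasks C8 early on the robust bis-silyl ether. Hg(ClO4)2 and CaCO3 in THF/H2O at 0 °C would give the prenyl ketone F10. HF·pyridine would then give the C2 alcohol F11, and Dess–Martin periodinane with NaHCO3, usable once sulfur is gone, would give the diketone F12. Bu4NF/AcOH would give the α-ketol F13, and acylation with 23 (DMAP, pyridine) would give 25. All of these steps would be kept buffered to hold the alkene in place.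

**Further compounds**

F1 | step 9 | hydroxymethyl ketone (hydroxyacetyl on C6; C1 OTBS, C2 OTES) | CC(C)(C)[Si](C)(C)O[C@@H]1[C@@H](O[Si](CC)(CC)CC)[C@@]2(C)O[C@H]2C[C@H]1C(=O)CO
F2 | step 9 | triethylsilyloxymethyl ketone | CC(C)(C)[Si](C)(C)O[C@@H]1[C@@H](O[Si](CC)(CC)CC)[C@@]2(C)O[C@H]2C[C@H]1C(=O)CO[Si](CC)(CC)CC
F3 | step 9 | C7 tertiary carbinol with C14 OTES and C8 prenyl dithiane | CC(C)(C)[Si](C)(C)O[C@@H]1[C@@H](O[Si](CC)(CC)CC)[C@@]2(C)O[C@H]2C[C@H]1[C@@](O)(CO[Si](CC)(CC)CC)C3(CC=C(C)C)SCCCS3
F4 | step 9 | triol (C2, C7 and C14 hydroxyls; C1 OTBS) | CC(C)(C)[Si](C)(C)O[C@@H]1[C@@H](O)[C@@]2(C)O[C@H]2C[C@H]1[C@@](O)(CO)C3(CC=C(C)C)SCCCS3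
F5 | step 9 | C14 monotosylate of F4 | CC(C)(C)[Si](C)(C)O[C@@H]1[C@@H](O)[C@@]2(C)O[C@H]2C[C@H]1[C@@](O)(COS(=O)(=O)c3ccc(C)cc3)C4(CC=C(C)C)SCCCS4
F6 | step 15 | C10 hydroperoxide with C11 isopropenyl terminus (C10 epimers) | CC(C)CC(=O)O[C@@H]1C(=O)[C@@]2(C)O[C@H]2C[C@H]1[C@]3(C(=O)CC(OO)C(C)=C)CO3
F7 | step 15 | C10 β-hydroxy ketone with isopropenyl terminus (C10 epimers) | CC(C)CC(=O)O[C@@H]1C(=O)[C@@]2(C)O[C@H]2C[C@H]1[C@]3(C(=O)CC(O)C(C)=C)CO3
F8 | step 15 | C10 hydroxy C11 triethylsilyl peroxide (C10 epimers) | CC(C)CC(=O)O[C@@H]1C(=O)[C@@]2(C)O[C@H]2C[C@H]1[C@]3(C(=O)CC(O)C(C)(C)OO[Si](CC)(CC)CC)CO3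
F9 | step 15 | (E)-enone C11 triethylsilyl peroxide | CC(C)CC(=O)O[C@@H]1C(=O)[C@@]2(C)O[C@H]2C[C@H]1[C@]3(C(=O)/C=C/C(C)(C)OO[Si](CC)(CC)CC)CO3
F10 | step 14 | prenyl ketone with C1 OTBS and C2 OTES | CC(C)(C)[Si](C)(C)O[C@@H]1[C@@H](O[Si](CC)(CC)CC)[C@@]2(C)O[C@H]2C[C@H]1[C@]3(C(=O)CC=C(C)C)CO3
F11 | step 14 | prenyl ketone with C2 OH and C1 OTBS | CC(C)(C)[Si](C)(C)O[C@@H]1[C@@H](O)[C@@]2(C)O[C@H]2C[C@H]1[C@]3(C(=O)CC=C(C)C)CO3
F12 | step 14 | C2,C8 diketone with C1 OTBS | CC(C)(C)[Si](C)(C)O[C@@H]1C(=O)[C@@]2(C)O[C@H]2C[C@H]1[C@]3(C(=O)CC=C(C)C)CO3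
F13 | step 14 | C2,C8 diketone with C1 OH | O[C@@H]1C(=O)[C@@]2(C)O[C@H]2C[C@H]1[C@]3(C(=O)CC=C(C)C)CO3
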